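in all of them: Q 20 mM

| flask | Z | remark | time |
|---|---|---|---|
| green | 0.05 mol% | run made earlier |  |
| amber | 0.075 mol% | run made earlier |  |
| flask | 0.1 mol% |  | 50 h |

| run | time / h | J / % | G / % |
|---|---|---|---|
| green | 10.0 | 3 | 42 |
| green | 20.0 | 11 | 42 |
| green | 30.0 | 12 | 41 |
| green | 40.0 | 16 | 43 |
| green | 48.0 | 14 | 41 |
| amber | 10.0 | 7 | 42 |
| amber | 20.0 | 11 | 39 |
| amber | 30.0 | 17 | 42 |
| amber | 40.0 | 19 | 40 |
| amber | 48.0 | 23 | 42 |

(scatter of a reading: 1.5 percentage points)

- as a solid, counted per litre of solution: Q
- what may be going on: G + Z <-> J + Z; J + Z <-> D + Z; Q <-> G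
- at the start none of Q is in solution
- G means what is dissolved; the solid is not counted in it

1. J at 50 h, in percent of the Q charged
2. concentration of G in solution at 50 h, in percent of saturation

G is the easy line: in both runs it reads between 39 % and 43 % with no trend, though Z differs. So I take [G] as held at saturation by solid Q, and the step from G to J as pseudo-zero-order in G, going with [Z]. This flask then has 100 h of green-time, the reaction time multiplied by its loading over the green loading. The test: the amber run at 20.0 h has 30.0 h of green-time and reads J 11 %, and the green run at 30.0 h reads 12 %. The amber run ends at 72.0 h with J 23 %. Its last step, from 60.0 h, carried straight on gives 32.3 %, but J can go on to D, so I commit to less. The forecast says J 26 % (22 % to 31 %) and 99 % of saturation (93 % to 100 %), reasoning that “solid should just survive”.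

The flask gives J 23.6 % and 99.4 % of saturation.

    G + Z ⇌ J + Z, rate k1*[G]*[Z] forward; the back reaction follows from the equilibrium constant (K = 0.920, k = 1400 /M/h)
    J + Z ⇌ D + Z, rate k2*[Z]*[J] forward; the back reaction follows from the equilibrium constant (K = 12.0, k = 680 /M/h)
    Q ⇌ G, rate k3*(cs3 - [G]) while solid is left; crystals form when [G] > cs3 (solubility = 8.40 mM, k = 1.80 /h)

In this flask half the dissolving of Q up to 50 h is done by 1.24 h, much sooner than half of the step from G to J at 19.3 h, and at 50.0 h Q still stands at 24.3 % with G at 41.7 %. The neighbour flask with 0.025 mol% of Z, read at 50 h, has 25.0 h of green-time, the 100 h of this flask scaled by the loadings, and gives J 11.2 %; the green run reads 11 % at 20.0 h and 12 % at 30.0 h.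

All runs were computed for substances that don't exist, noise included.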